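**Plan**
1. Retrosynthetic cuts, in order: (a) the bond between the allylic CH2 of the 2‑methylene‑3‑oxobutyl chain and C5 of the furan‑2(5H)‑one ring; (b) the C–C bond to the acetoxymethyl carbon (formaldehyde, Morita–Baylis–Hillman); (c) the ArO–CH2 bond (vinyloxirane, then oxidation to the vinyl ketone); (d) the pyranone ring of the coumarin at C4–C4a and O1–C2 (ethyl propiolate on 2‑methoxyresorcinol).
2. Forward order: the coumarin pyranone ring is closed first; the four‑carbon chain is grown on O7 and turned into an MBH acetate; the furanone ring is not built but delivered as aromatic 3‑methyl‑2‑silyloxyfuran and dearomatised in the last step, which joins the two halves without protecting groups.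
3. Enabling feature: the CH2 to be bonded is the allylic terminus of a C(=CH2)–C(=O) unit (a 2‑acylallyl group, the retron of an SN2′/SN2′ substitution on an MBH acetate that returns the exocyclic methylene). Its partner is C5, the γ‑carbon of the α‑methylbutenolide ring O1–C2(=O)–C3(Me)=C4–C5, which is the nucleophilic carbon of the corresponding 2‑silyloxyfuran.
4. Stereochemistry: the only stereocentre (furanone C5, R) is created in the coupling by a chiral amide–phosphine catalyst (bond formation on the Re face of furan C5); the carbinol centre formed in the epoxide opening is racemic and is erased by oxidation.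

Key step: step 7

Assumption: the sense of induction of the binaphthyl amide–phosphine with an unsubstituted CH2 terminus cannot be fixed on paper; the route is written with the (R)‑catalyst, and the equally accessible (S)‑catalyst takes its place if the Si‑face product should prevail.

**Route**

Step 1
Reactants: 1 2‑methoxybenzene‑1,3‑diol (2‑methoxyresorcinol); 2 ethyl propiolate
Product: 4 7‑hydroxy‑8‑methoxy‑2H‑chromen‑2‑one, via ethyl (Z)‑3‑(2,4‑dihydroxy‑3‑methoxyphenyl)acrylate 3 (not isolated)
Conditions: ZnCl2 (1 equiv), 1,4‑dioxane, 100 °C; aq. HCl work‑up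
Reagents that add atoms: none
Why: Pechmann‑type coumarin synthesis with a propiolate (ZnCl2‑mediated hydroarylation ortho/para to the two hydroxyl groups, then lactonisation of the Z‑cinnamate with loss of ethanol); C4 and C6 of the symmetric diol are equivalent, so only the 7‑hydroxy‑8‑methoxy isomer can form.

Step 2
Reactants: 4 7‑hydroxy‑8‑methoxy‑2H‑chromen‑2‑one; 5 2‑vinyloxirane (butadiene monoxide, racemic)
Product: 6 7‑[(2‑hydroxybut‑3‑en‑1‑yl)oxy]‑8‑methoxy‑2H‑chromen‑2‑one (racemic)
Conditions: 5 (3 equiv), K2CO3 (0.3 equiv), DMF, 80 °C, sealed tube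
Reagents that add atoms: none
Why: base‑mediated SN2 opening of the epoxide by the phenoxide at the unhindered terminal CH2 (the normal site under basic conditions) should give the 1‑aryloxy‑3‑buten‑2‑ol; its stereocentre is irrelevant because step 3 removes it.

Step 3
Reactants: 6 7‑[(2‑hydroxybut‑3‑en‑1‑yl)oxy]‑8‑methoxy‑2H‑chromen‑2‑one
Product: 7 8‑methoxy‑7‑[(2‑oxobut‑3‑en‑1‑yl)oxy]‑2H‑chromen‑2‑one
Conditions: Dess–Martin periodinane, CH2Cl2, 0 °C to rt; used at once
Reagents that add atoms: none
Why: Dess–Martin oxidation of a secondary allylic alcohol to the vinyl ketone proceeds under neutral, non‑nucleophilic conditions that should leave the coumarin lactone and the new enone untouched.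

Step 4
Reactants: 7 8‑methoxy‑7‑[(2‑oxobut‑3‑en‑1‑yl)oxy]‑2H‑chromen‑2‑one
Product: 8 7‑{[3‑(hydroxymethyl)‑2‑oxobut‑3‑en‑1‑yl]oxy}‑8‑methoxy‑2H‑chromen‑2‑one
Conditions: aq. HCHO (37 %, 3 equiv), DABCO (0.3 equiv), THF/H2O, 0 °C to rt
Reagents that add atoms: formaldehyde (37 % aq.), C=O
Why: Morita–Baylis–Hillman reaction, in which DABCO adds only to the unsubstituted vinyl ketone (the β‑substituted, arene‑conjugated coumarin C3=C4 bond is inert) and the ammonium enolate is trapped by the most reactive aldehyde, formaldehyde.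

Step 5
Reactants: 8 7‑{[3‑(hydroxymethyl)‑2‑oxobut‑3‑en‑1‑yl]oxy}‑8‑methoxy‑2H‑chromen‑2‑one
Product: 9 4‑[(8‑methoxy‑2‑oxo‑2H‑chromen‑7‑yl)oxy]‑2‑methylidene‑3‑oxobutyl acetate
Conditions: Ac2O, pyridine, DMAP (cat.), CH2Cl2, 0 °C
Reagents that add atoms: acetic anhydride, CC(=O)OC(C)=O
Why: standard O‑acetylation of the primary allylic alcohol makes the MBH acetate needed for Lewis‑base catalysis; any reversible SN2′ exchange is harmless because both allyl termini are CH2 groups.

Step 6
Reactants: 10 3‑methylfuran‑2(5H)‑one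
Product: 11 trimethyl[(3‑methylfuran‑2‑yl)oxy]silane
Conditions: TMSOTf, Et3N, Et2O, 0 °C; filtration and distillation under argon
Reagents that add atoms: trimethylsilyl trifluoromethanesulfonate, C[Si](C)(C)OS(=O)(=O)C(F)(F)F
Why: soft enolisation (O‑silylation of the lactone carbonyl, then γ‑deprotonation by the amine) gives the aromatic 2‑silyloxyfuran, the standard way to make vinylogous Mukaiyama donors.

Step 7
Reactants: 9 4‑[(8‑methoxy‑2‑oxo‑2H‑chromen‑7‑yl)oxy]‑2‑methylidene‑3‑oxobutyl acetate; 11 trimethyl[(3‑methylfuran‑2‑yl)oxy]silane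
Product: 13 8‑methoxy‑7‑({3‑[((2R)‑4‑methyl‑5‑oxo‑2,5‑dihydrofuran‑2‑yl)methyl]‑2‑oxobut‑3‑en‑1‑yl}oxy)‑2H‑chromen‑2‑one, via allylphosphonium acetate 12 (not isolated)
Conditions: 11 (1.5 equiv), (R)‑N‑[2′‑(diphenylphosphanyl)‑1,1′‑binaphthalen‑2‑yl]acetamide (10 mol %), H2O (5 equiv), toluene, rt
Reagents that add atoms: none
Why: Chiral phosphine‑catalysed allylic substitution of a Morita–Baylis–Hillman acetate by a 2‑silyloxyfuran, a vinylogous Mukaiyama‑type SN2′/SN2′ relay: the phosphine adds to the =CH2 terminus of 9 and expels acetate to give the 2‑acylallylphosphonium ion 12, C5 of furan 11 then attacks the new =CH2 terminus and expels the phosphine, which regenerates the exocyclic methylene of the enone, and acetate/water remove the silyl group to unveil the lactone C=O. The closest known reaction type is the amide–phosphine‑catalysed substitution of aryl‑substituted MBH acetates of vinyl ketones and acrylates with 2‑trimethylsilyloxyfuran to give 5‑allylated furan‑2(5H)‑ones; here it is applied to a formaldehyde‑derived MBH acetate and a 3‑methylated furan. No ring is closed: the furanone ring is delivered ready‑made as the aromatic furan and is dearomatised by the C–C bond formation. The new stereocentre C5 (R) results from bond formation on the Re face of furan C5 and is controlled by the catalyst alone, whose amide N–H binds the ketone/enolate oxygen of 12 while the binaphthyl–PPh2 unit blocks one side of the allyl terminus so that the furan can stack (endo, Diels–Alder‑like) in only one orientation. Site selectivity in the furan (C5 over C3) is secured by the 3‑methyl group and the intrinsic γ‑preference of 2‑silyloxyfurans, and regioselectivity in the electrophile is no issue because both termini of the 2‑acylallyl unit are CH2 groups, so every SN2/SN2′ path converges on one constitution. Chemoselectivity over the coumarin C3=C4 bond is secured because only the unhindered ketone‑conjugated methylene takes up the phosphine and only it carries an allylic leaving group, and the neutral medium should leave the base‑labile C5–H of the product untouched.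

**Compound list**
1 | 2‑methoxybenzene‑1,3‑diol (2‑methoxyresorcinol) | COc1c(O)cccc1O | starting material
2 | ethyl propiolate | C#CC(=O)OCC | starting material
3 | ethyl (2Z)‑3‑(2,4‑dihydroxy‑3‑methoxyphenyl)prop‑2‑enoate | CCOC(=O)/C=C\c1ccc(O)c(OC)c1O | intermediate
4 | 7‑hydroxy‑8‑methoxy‑2H‑chromen‑2‑one | COc1c(O)ccc2ccc(=O)oc12 | intermediate
5 | 2‑vinyloxirane (racemic) | C=CC1CO1 | starting material
6 | 7‑[(2‑hydroxybut‑3‑en‑1‑yl)oxy]‑8‑methoxy‑2H‑chromen‑2‑one (racemic) | C=CC(O)COc1ccc2ccc(=O)oc2c1OC | intermediate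
7 | 8‑methoxy‑7‑[(2‑oxobut‑3‑en‑1‑yl)oxy]‑2H‑chromen‑2‑one | C=CC(=O)COc1ccc2ccc(=O)oc2c1OC | intermediate
8 | 7‑{[3‑(hydroxymethyl)‑2‑oxobut‑3‑en‑1‑yl]oxy}‑8‑methoxy‑2H‑chromen‑2‑one | C=C(CO)C(=O)COc1ccc2ccc(=O)oc2c1OC | intermediate
9 | 4‑[(8‑methoxy‑2‑oxo‑2H‑chromen‑7‑yl)oxy]‑2‑methylidene‑3‑oxobutyl acetate | CC(=O)OCC(=C)C(=O)COc1ccc2ccc(=O)oc2c1OC | intermediate
10 | 3‑methylfuran‑2(5H)‑one | CC1=CCOC1=O | starting material
11 | trimethyl[(3‑methylfuran‑2‑yl)oxy]silane | Cc1ccoc1O[Si](C)(C)C | intermediate
12 | [(R)‑2′‑acetamido‑1,1′‑binaphthalen‑2‑yl]{4‑[(8‑methoxy‑2‑oxo‑2H‑chromen‑7‑yl)oxy]‑2‑methylidene‑3‑oxobutyl}diphenylphosphonium acetate (axial R configuration not expressible in SMILES) | CC(=O)Nc1ccc2ccccc2c1-c1c([P+](CC(=C)C(=O)COc2ccc3ccc(=O)oc3c2OC)(c2ccccc2)c2ccccc2)ccc2ccccc12.CC(=O)[O-] | intermediate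
13 | 8‑methoxy‑7‑({3‑[((2R)‑4‑methyl‑5‑oxo‑2,5‑dihydrofuran‑2‑yl)methyl]‑2‑oxobut‑3‑en‑1‑yl}oxy)‑2H‑chromen‑2‑one | C=C(C[C@@H]1C=C(C)C(=O)O1)C(=O)COc1ccc2ccc(=O)oc2c1OC | target

**Count**
Total steps: 7. Longest linear sequence: 6 (steps 1–5 and 7); step 6 is a one‑step side branch.

**Steps most likely to fail**

1. Step 7: enantioface discrimination at furan C5 may be poor, because the electrophilic terminus is an unsubstituted CH2 and cannot relay the chirality of the catalyst; an uncatalysed conjugate addition–elimination of the furan to the enone could also erode the selectivity. Fallback, setting out from 9 and 11 and coming back at 13: the same coupling is run with achiral triphenylphosphine (20 mol %, toluene/H2O, rt), which should give 13 together with its mirror image, 8‑methoxy‑7‑({3‑[((2S)‑4‑methyl‑5‑oxo‑2,5‑dihydrofuran‑2‑yl)methyl]‑2‑oxobut‑3‑en‑1‑yl}oxy)‑2H‑chromen‑2‑one F1. The two are then separated by preparative chromatography on a chiral stationary phase (amylose tris(3,5‑dimethylphenylcarbamate), supercritical CO2/MeOH), so that stereocontrol by catalyst is replaced by resolution.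

2. Step 4: base‑induced self‑condensation of the aryloxymethyl vinyl ketone (Rauhut–Currier dimerisation, polymerisation) may outrun the capture of formaldehyde. Fallback, setting out from 4 and coming back at 9, which avoids the vinyl ketone and the MBH reaction altogether:
   - O‑alkylation of 4 with tert‑butyl bromoacetate (K2CO3, acetone, reflux) should give tert‑butyl [(8‑methoxy‑2‑oxo‑2H‑chromen‑7‑yl)oxy]acetate F2.
   - TFA/CH2Cl2 cleaves the ester to [(8‑methoxy‑2‑oxo‑2H‑chromen‑7‑yl)oxy]acetic acid F3.
   - Oxalyl chloride with catalytic DMF converts this into [(8‑methoxy‑2‑oxo‑2H‑chromen‑7‑yl)oxy]acetyl chloride F4.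
   - Stille acylation of F4 (Pd2(dba)3, tri(2‑furyl)phosphine, toluene, 50 °C) with 2‑(tributylstannyl)prop‑2‑en‑1‑yl acetate F5 forms the C(=O)–C(=CH2) bond and delivers 9 directly. F5 is prepared by Mo‑catalysed α‑selective hydrostannation of propargyl acetate with Bu3SnH.

3. Step 2: regiocontrol in the epoxide opening may be lost (attack at the allylic carbon or SN2′), and the product alkoxide may add to further epoxide, both made worse by the low nucleophilicity of the coumarin phenoxide. Fallback, setting out from 4 and coming back at 6, which fixes the ether oxygen on the terminal carbon by construction: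
   - O‑alkylation of 4 with 2‑bromo‑1,1‑diethoxyethane (K2CO3, KI cat., DMF, 100 °C) should give 7‑(2,2‑diethoxyethoxy)‑8‑methoxy‑2H‑chromen‑2‑one F6.
   - Aqueous acid (1 M HCl/THF) releases [(8‑methoxy‑2‑oxo‑2H‑chromen‑7‑yl)oxy]acetaldehyde F7.
   - Nozaki–Hiyama–Kishi vinylation (vinyl bromide, CrCl2, NiCl2 cat., DMF, rt), which is selective for the aldehyde over the lactone, gives 6.

**Further compounds**
F1 | step 7 | 8‑methoxy‑7‑({3‑[((2S)‑4‑methyl‑5‑oxo‑2,5‑dihydrofuran‑2‑yl)methyl]‑2‑oxobut‑3‑en‑1‑yl}oxy)‑2H‑chromen‑2‑one | C=C(C[C@H]1C=C(C)C(=O)O1)C(=O)COc1ccc2ccc(=O)oc2c1OC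
F2 | step 4 | tert‑butyl [(8‑methoxy‑2‑oxo‑2H‑chromen‑7‑yl)oxy]acetate | CC(C)(C)OC(=O)COc1ccc2ccc(=O)oc2c1OC
F3 | step 4 | [(8‑methoxy‑2‑oxo‑2H‑chromen‑7‑yl)oxy]acetic acid | OC(=O)COc1ccc2ccc(=O)oc2c1OC
F4 | step 4 | [(8‑methoxy‑2‑oxo‑2H‑chromen‑7‑yl)oxy]acetyl chloride | ClC(=O)COc1ccc2ccc(=O)oc2c1OC
F5 | step 4 | 2‑(tributylstannyl)prop‑2‑en‑1‑yl acetate | CC(=O)OCC(=C)[Sn](CCCC)(CCCC)CCCC
F6 | step 2 | 7‑(2,2‑diethoxyethoxy)‑8‑methoxy‑2H‑chromen‑2‑one | CCOC(COc1ccc2ccc(=O)oc2c1OC)OCC
F7 | step 2 | [(8‑methoxy‑2‑oxo‑2H‑chromen‑7‑yl)oxy]acetaldehyde | O=CCOc1ccc2ccc(=O)oc2c1OC
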